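**Retrosynthetic overview**
- The target is an 8-O-4′-type α-aryloxy propiophenone; both benzene rings are bought and no ring is formed.
- Last bond made: aryl–C(=O), by a nickel-catalysed electroreductive acyl–aryl coupling of an S-(2-pyridyl) thioester with 5-iodo-1,2,3-trimethoxybenzene.
- Before that: C(acyl)–S activation of the free (S)-2-aryloxypropanoic acid (Mukaiyama thioesterification).
- First bond made: ArO–C(sp3), by SN2 with inversion of (E)-4-propenylsyringol phenoxide on (R)-2-chloropropanoic acid, which supplies the only stereocentre.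
- Order: ether C–O (sets S), then thioester, then ketone C–C.

Assumption: (E)-2,6-dimethoxy-4-(prop-1-en-1-yl)phenol (trans-4-propenylsyringol), (R)-2-chloropropanoic acid (the D-alanine-derived enantiomer) and 5-iodo-1,2,3-trimethoxybenzene are bought as such, the phenol as the pure E isomer.

**Step 1**
Reactants: 1 (E)-2,6-dimethoxy-4-(prop-1-en-1-yl)phenol; 2 (R)-2-chloropropanoic acid
Product: 3 (S)-2-[2,6-dimethoxy-4-[(E)-prop-1-en-1-yl]phenoxy]propanoic acid
Conditions: 1 (1.2 equiv), NaH (2.3 equiv), THF–DMF (9:1), 0 °C, then 2 (1.0 equiv), 60 °C; aq. HCl to pH 2, NaHCO3 extraction to remove excess 1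
Reagents that add atoms: none
Why: Williamson ether synthesis in which the sodium phenoxide displaces chloride from the sodium carboxylate of 2 by SN2 with clean inversion (R to S), the carboxylate form keeping C-α non-enolisable and NaCl precipitating from THF so that chloride exchange does not erode the ee.

**Step 2**
Reactants: 3 (S)-2-[2,6-dimethoxy-4-[(E)-prop-1-en-1-yl]phenoxy]propanoic acid
Product: 4 S-(pyridin-2-yl) (S)-2-[2,6-dimethoxy-4-[(E)-prop-1-en-1-yl]phenoxy]propanethioate
Conditions: 2,2'-dipyridyl disulfide (1.2 equiv), PPh3 (1.2 equiv), CH2Cl2, 0 °C to rt; short silica plug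
Reagents that add atoms: 2,2'-dipyridyl disulfide, c1ccc(SSc2ccccn2)nc1
Why: Mukaiyama redox condensation (thioesterification via an acyloxyphosphonium ion) runs without base or acid, so the α-aryloxy stereocentre is retained and the acid-sensitive propenyl arene is untouched.

**Step 3**
Reactants: 4 S-(pyridin-2-yl) (S)-2-[2,6-dimethoxy-4-[(E)-prop-1-en-1-yl]phenoxy]propanethioate; 5 5-iodo-1,2,3-trimethoxybenzene
Product: 6 (S)-2-[2,6-dimethoxy-4-[(E)-prop-1-en-1-yl]phenoxy]-1-(3,4,5-trimethoxyphenyl)propan-1-one
Conditions: 5 (1.5 equiv), NiBr2·dme (10 mol%), 4,4'-di-tert-butyl-2,2'-bipyridine (dtbbpy, 12 mol%), nBu4NBF4 (0.1 M), DMA, undivided cell, Zn anode, reticulated vitreous carbon cathode, constant current 3 mA cm-2, 2.3 F mol-1, 20 °C, Ar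
Reagents that add atoms: none
Why: Proposed new method: a nickel-catalysed electroreductive acyl–aryl cross-electrophile coupling in which cathodically formed zerovalent nickel–dtbbpy adds first to the C–I bond of 5, the divalent aryl–nickel species is reduced at the cathode to monovalent aryl–nickel, this undergoes pyridine-directed oxidative addition into the C(acyl)–S bond of 4, and the trivalent acyl(aryl)nickel reductively eliminates the ketone while Zn2+ from the anode scavenges pyridine-2-thiolate; no radical or enolate is formed at C-α and the catalyst holds the cathode near −1.3 V vs SCE, short of what the product ketone, its α-aryloxy C–O bond or the propenyl group need, so the stereocentre is carried through with retention and the E-alkene is kept; closest known reaction type: Zn- or Mn-driven nickel-catalysed ketone synthesis from S-(2-pyridyl) thioesters and alkyl iodides, and nickel/bipyridine-catalysed electroreductive cross-electrophile couplings of aryl halides, neither shown for an aryl iodide with an enantioenriched α-aryloxy thioester.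

**Compound list**
1 | (E)-2,6-dimethoxy-4-(prop-1-en-1-yl)phenol | C/C=C/c1cc(OC)c(O)c(OC)c1 | starting material
2 | (R)-2-chloropropanoic acid | C[C@@H](Cl)C(=O)O | starting material
3 | (S)-2-[2,6-dimethoxy-4-[(E)-prop-1-en-1-yl]phenoxy]propanoic acid | C/C=C/c1cc(OC)c(O[C@@H](C)C(=O)O)c(OC)c1 | intermediate
4 | S-(pyridin-2-yl) (S)-2-[2,6-dimethoxy-4-[(E)-prop-1-en-1-yl]phenoxy]propanethioate | C/C=C/c1cc(OC)c(O[C@@H](C)C(=O)Sc2ccccn2)c(OC)c1 | intermediate
5 | 5-iodo-1,2,3-trimethoxybenzene | COc1cc(I)cc(OC)c1OC | starting material
6 | (S)-2-[2,6-dimethoxy-4-[(E)-prop-1-en-1-yl]phenoxy]-1-(3,4,5-trimethoxyphenyl)propan-1-one | C/C=C/c1cc(OC)c(O[C@@H](C)C(=O)c2cc(OC)c(OC)c(OC)c2)c(OC)c1 | target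

**Step count and risks**
Total steps: 3. Longest linear sequence: 3 (1 or 2 → 3 → 4 → 6).

Steps most likely to fail:

Step 3 (the proposed new coupling). Risks are homocoupling of 5 to the biaryl, decarbonylation of the acyl–nickel species, over-reduction of the α-aryloxy ketone if the charge is overrun, and loss of ee through electrogenerated base. The fallback uses known chemistry, sets out from 4 and 5 and comes back at 6. Iodine–magnesium exchange of 5 with iPrMgCl·LiCl (THF, 0 °C to rt) gives (3,4,5-trimethoxyphenyl)magnesium chloride F3. This is added (1.05 equiv) to 4 in THF at −78 °C (Mukaiyama ketone synthesis from S-(2-pyridyl) thioates). The magnesium chelate of the tetrahedral adduct holds the reaction at the ketone stage, and the low temperature with near-stoichiometric Grignard reagent protects C-α.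

Step 1. Risks are a sluggish SN2 by the di-ortho-substituted phenoxide and partial loss of ee through chloride exchange or an α-lactone (retention) pathway. The ee of 3 is checked by chiral HPLC. The fallback sets out from 1 and comes back at 3. A Mitsunobu reaction of 1 with bought methyl (R)-lactate (C[C@@H](O)C(=O)OC), PPh3 and DIAD in THF at 0 °C to rt gives, with inversion, methyl (S)-2-[2,6-dimethoxy-4-[(E)-prop-1-en-1-yl]phenoxy]propanoate F1. Saponification with LiOH in THF/H2O at 0 °C then gives 3.

Step 2. Risks are hydrolysis of the activated thioester on silica, co-elution with triphenylphosphine oxide and slight epimerisation of the active ester. The fallback sets out from 3 and comes back at 6, bypassing 4. Treatment of 3 with 1-chloro-N,N,2-trimethylprop-1-en-1-amine (1.1 equiv) in CH2Cl2 at 0 °C forms, without HCl or base, (S)-2-[2,6-dimethoxy-4-[(E)-prop-1-en-1-yl]phenoxy]propanoyl chloride F2. After evaporation and a change to DMA, crude F2 is electrolysed with 5 under the nickel conditions of step 3.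

**Further compounds**
F1 | step 1 | methyl (S)-2-[2,6-dimethoxy-4-[(E)-prop-1-en-1-yl]phenoxy]propanoate | C/C=C/c1cc(OC)c(O[C@@H](C)C(=O)OC)c(OC)c1
F2 | step 2 | (S)-2-[2,6-dimethoxy-4-[(E)-prop-1-en-1-yl]phenoxy]propanoyl chloride | C/C=C/c1cc(OC)c(O[C@@H](C)C(Cl)=O)c(OC)c1
F3 | step 3 | (3,4,5-trimethoxyphenyl)magnesium chloride (LiCl complex) | COc1cc([Mg]Cl)cc(OC)c1OC
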